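The cyclohexane ring is cut into two three-carbon pieces (quinic acid numbering): C2–C3–C4, a hydroxyacetone unit that is nucleophilic at C2 and C4 while C3 is a ketone, and C5–C6–C1 with the carboxyl, a formylpyruvate unit that is electrophilic at C5 and C1. The key step uses the 1,3-placement of the C1 and C5 oxygens around the C3 oxygen: in one flask a copper-catalysed hetero-Diels–Alder reaction joins C4 to C5 through a temporary dihydropyran, and its hydrolysis frees a 2,6-diketo ester that closes C2–C1 by the aldol of dehydroquinate biosynthesis. Its precursors are an alkoxy oxobutenoate and an enediol bis-silyl ether; reduction, galloylation and hydrogenolysis follow.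

Key step: step 3

Locants used throughout: C1 carries OH and the carboxyl carbon C7; C2 and C6 are the ring CH2 groups; C3, C4 and C5 carry the three ester oxygens, with C3–O cis to C4–O and C5–O cis to the carboxyl.

Remark (assumption): the face selection of Cu(OTf)2 with the (R,R)-tBu-box ligand is taken from the square-planar chelate model, which predicts attack on the C5 face leading to the 5R series; should the adduct prove antipodal, the (S,S) ligand is used and nothing else changes.

Remark (assumption): benzyl chlorooxoacetate and 3,4,5-tris(benzyloxy)benzoyl chloride are taken as commercial.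

Step 1
Reactants: 1 tert-butyl vinyl ether; 2 benzyl chlorooxoacetate
Product: 3 benzyl (3E)-4-(tert-butoxy)-2-oxobut-3-enoate
Conditions: pyridine (1.2 equiv), CH2Cl2, 0 °C to rt
Reagents that add atoms: none
Why: Acylation of the electron-rich enol ether at its β-carbon by the acylpyridinium of 2, followed by loss of HCl (enol ether acylation of the Friedel–Crafts type), should give the conjugated E-alkoxy enone, pyridine keeping the medium non-acidic so that the tert-butyl group stays on; no stereocentre is formed.

Step 2
Reactants: 4 hydroxyacetone
Product: 5 (Z)-1,2-bis(trimethylsilyloxy)prop-1-ene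
Conditions: Me3SiOTf (2.2 equiv), Et3N (2.6 equiv), Et2O, 0 °C to rt; distillation
Reagents that add atoms: trimethylsilyl trifluoromethanesulfonate, C[Si](C)(C)OS(=O)(=O)C(F)(F)F
Why: O-Silylation followed by soft enolisation (enol silane formation under equilibrating conditions) should favour the more substituted, oxygen-bearing C3=C4 enol, giving the enediol bis-silyl ether; no stereocentre is formed and the Z/E ratio is immaterial for step 3.

Step 3
Reactants: 3 benzyl (3E)-4-(tert-butoxy)-2-oxobut-3-enoate; 5 (Z)-1,2-bis(trimethylsilyloxy)prop-1-ene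
Product: 9 benzyl (1R,3R,4S)-3-(tert-butoxy)-1,4-dihydroxy-5-oxocyclohexane-1-carboxylate (benzyl 5-O-tert-butyl-3-dehydroquinate), via cycloadduct 6 (not isolated), via erythro diketo ester 7 (not isolated), via threo diketo ester 8 (not isolated)
Conditions: Cu(OTf)2 (10 mol%), (R,R)-tBu-box (11 mol%), THF, −78 to −20 °C; then citric acid (0.2 equiv), THF/H2O, 0 °C; then KH2PO4/K2HPO4 buffer pH 7.5, rt
Reagents that add atoms: none
Why: The divalent copper complex chelates the 1,2-dicarbonyl unit of 3, and its s-cis C1=O/C6=C5 heterodiene undergoes an inverse-electron-demand hetero-Diels–Alder reaction with 5 in which the less substituted C4 bonds to C5 and the carbonyl oxygen to C3 (charge develops at the tertiary, silyloxy-stabilised C3), giving dihydropyran 6; the closest known reactions are copper–bis(oxazoline)-catalysed cycloadditions of 4-alkoxy-2-oxobut-3-enoates with enol ethers and enol silanes. Mild aqueous acid then hydrolyses the silyl ketal and silyl ether, the hemiketal opens to the 2-oxo ester 7, and at pH 7.5 the methyl ketone enolises and adds to the C1 keto group, the same aldol that closes the ring in dehydroquinate biosynthesis. The temporary dihydropyran closes by [4+2] cycloaddition and the cyclohexane by a 6-(enolendo)-exo-trig aldol, the only aldol of 8 that gives an unstrained ring. C5 is set by the ligand, which leaves one face of the chelated heterodiene open; C4, α to the C3 carbonyl and more acidic than the C2 methyl, epimerises through the enediol (7 to 8, and again in 9), so the chair-like aldol transition state and the product with equatorial 4-OH and 5-O-tert-butyl should be favoured whatever the endo/exo outcome of the cycloaddition; C1 follows from the same chair with the ester equatorial and cis to the C5 oxygen, and the aldol is reversible. The step needs attack through C4 and not C2 (secured by the enol silane regiochemistry of 5) and aldol faster than β-elimination at C5 (tert-butoxide is a very poor leaving group and the medium is neutral); no amine is present that could displace the alkoxy group of 3.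

Step 4
Reactants: 9 benzyl (1R,3R,4S)-3-(tert-butoxy)-1,4-dihydroxy-5-oxocyclohexane-1-carboxylate
Product: 10 benzyl (1S,3R,4R,5R)-3-(tert-butoxy)-1,4,5-trihydroxycyclohexane-1-carboxylate (benzyl 5-O-tert-butylquinate)
Conditions: LiBH(s-Bu)3 (3.5 equiv), THF, −78 °C; then MeOH, KH2PO4/K2HPO4 buffer pH 7, 30% H2O2, 0 °C
Reagents that add atoms: none
Why: Substrate-controlled ketone reduction with a bulky trialkylborohydride should deliver hydride along the equatorial trajectory, away from the axial C1 oxygen, to give the axial C3 alcohol cis to the C4 and C1 hydroxyls, the benzyl ester being inert at −78 °C.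

Step 5
Reactants: 10 benzyl 5-O-tert-butylquinate
Product: 11 benzyl (1S,3R,4S,5R)-1,3,4,5-tetrahydroxycyclohexane-1-carboxylate (benzyl quinate)
Conditions: CF3CO2H/CH2Cl2 1:4, 0 °C to rt; evaporation from toluene
Reagents that add atoms: none
Why: Acidolysis of the tert-butyl ether (E1 loss of isobutene) should free the C5 hydroxyl while the benzyl ester, the secondary alcohols and the tertiary α-hydroxy ester (no stabilised cation, no lactonisation at rt) are untouched; no stereocentre changes.

Step 6
Reactants: 11 benzyl quinate; 12 3,4,5-tris(benzyloxy)benzoyl chloride (3.6 equiv in all; three equivalents end up in 13)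
Product: 13 benzyl 3,4,5-tris-O-[3,4,5-tris(benzyloxy)benzoyl]quinate
Conditions: pyridine, DMAP (0.2 equiv), CH2Cl2, 0 to 35 °C
Reagents that add atoms: 3,4,5-tris(benzyloxy)benzoyl chloride (second equivalent of 12), O=C(Cl)c1cc(OCc2ccccc2)c(OCc2ccccc2)c(OCc2ccccc2)c1; 3,4,5-tris(benzyloxy)benzoyl chloride (third equivalent of 12), O=C(Cl)c1cc(OCc2ccccc2)c(OCc2ccccc2)c(OCc2ccccc2)c1
Why: DMAP-catalysed acylation (nucleophilic catalysis through the acylpyridinium) should esterify the three secondary hydroxyls, each taking one acyl group from one molecule of 12, so that three molecules of 12 are consumed per molecule of 11, whereas the hindered tertiary C1 hydroxyl, deactivated by the geminal ester, stays free; configuration is retained because only O–H bonds react.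

Step 7
Reactants: 13 benzyl 3,4,5-tris-O-[3,4,5-tris(benzyloxy)benzoyl]quinate
Product: 14 3,4,5-tri-O-galloylquinic acid (target)
Conditions: H2 (1 atm), 10% Pd/C, THF/MeOH 1:1, rt
Reagents that add atoms: none
Why: Hydrogenolysis over palladium should cleave the nine benzyl aryl ethers and the benzyl ester in one operation, leaving the three aryl esters, the tertiary alcohol and all stereocentres intact.

Compound list
1 | tert-butyl vinyl ether | C=COC(C)(C)C | starting material
2 | benzyl chlorooxoacetate | O=C(Cl)C(=O)OCc1ccccc1 | starting material
3 | benzyl (3E)-4-(tert-butoxy)-2-oxobut-3-enoate | CC(C)(C)O/C=C/C(=O)C(=O)OCc1ccccc1 | intermediate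
4 | hydroxyacetone (1-hydroxypropan-2-one) | CC(=O)CO | starting material
5 | (Z)-1,2-bis(trimethylsilyloxy)prop-1-ene | C/C(O[Si](C)(C)C)=C/O[Si](C)(C)C | intermediate
6 | benzyl (2R,3R,4R)-4-(tert-butoxy)-2-methyl-2,3-bis(trimethylsilyloxy)-3,4-dihydro-2H-pyran-6-carboxylate (drawn as the endo adduct) | C[C@]1(O[Si](C)(C)C)OC(C(=O)OCc2ccccc2)=C[C@@H](OC(C)(C)C)[C@H]1O[Si](C)(C)C | intermediate
7 | benzyl (4R,5R)-4-(tert-butoxy)-5-hydroxy-2,6-dioxoheptanoate (erythro, first released from 6) | CC(=O)[C@H](O)[C@H](OC(C)(C)C)CC(=O)C(=O)OCc1ccccc1 | intermediate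
8 | benzyl (4R,5S)-4-(tert-butoxy)-5-hydroxy-2,6-dioxoheptanoate (threo, C4 epimer of 7) | CC(=O)[C@@H](O)[C@H](OC(C)(C)C)CC(=O)C(=O)OCc1ccccc1 | intermediate
9 | benzyl (1R,3R,4S)-3-(tert-butoxy)-1,4-dihydroxy-5-oxocyclohexane-1-carboxylate | CC(C)(C)O[C@@H]1C[C@](O)(C(=O)OCc2ccccc2)CC(=O)[C@H]1O | intermediate
10 | benzyl (1S,3R,4R,5R)-3-(tert-butoxy)-1,4,5-trihydroxycyclohexane-1-carboxylate | CC(C)(C)O[C@@H]1C[C@](O)(C(=O)OCc2ccccc2)C[C@@H](O)[C@H]1O | intermediate
11 | benzyl (1S,3R,4S,5R)-1,3,4,5-tetrahydroxycyclohexane-1-carboxylate (benzyl quinate) | O[C@@H]1C[C@](O)(C(=O)OCc2ccccc2)C[C@@H](O)[C@H]1O | intermediate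
12 | 3,4,5-tris(benzyloxy)benzoyl chloride | O=C(Cl)c1cc(OCc2ccccc2)c(OCc2ccccc2)c(OCc2ccccc2)c1 | starting material
13 | benzyl 3,4,5-tris-O-[3,4,5-tris(benzyloxy)benzoyl]quinate | O=C(O[C@@H]1C[C@](O)(C(=O)OCc2ccccc2)C[C@@H](OC(=O)c2cc(OCc3ccccc3)c(OCc3ccccc3)c(OCc3ccccc3)c2)[C@H]1OC(=O)c1cc(OCc2ccccc2)c(OCc2ccccc2)c(OCc2ccccc2)c1)c1cc(OCc2ccccc2)c(OCc2ccccc2)c(OCc2ccccc2)c1 | intermediate
14 | 3,4,5-tri-O-galloylquinic acid | O=C(O[C@@H]1C[C@](O)(C(=O)O)C[C@@H](OC(=O)c2cc(O)c(O)c(O)c2)[C@H]1OC(=O)c1cc(O)c(O)c(O)c1)c1cc(O)c(O)c(O)c1 | target

Total step count: 7. Longest linear sequence: 6 (steps 1, 3, 4, 5, 6, 7).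

Steps most likely to fail

Step 3. Epimerisation at C4 may be slower than ring closure, so that the 4,5-cis epimer is carried along beside 9; part of 8 may also be lost by β-elimination of tert-butanol, because C6–H is more acidic than the C2–H needed for the aldol. Fallback: the C4 question is moved into the reduction. The unseparated mixture of 9 and its C4 epimer, benzyl (1R,3R,4R)-3-(tert-butoxy)-1,4-dihydroxy-5-oxocyclohexane-1-carboxylate F1, is treated with a ketoreductase (NADPH, glucose/glucose dehydrogenase recycling, KH2PO4/K2HPO4 buffer pH 8, DMSO cosolvent, 30 °C). The enzyme is chosen from a panel to reduce 9 only, on the face that gives the axial 3-OH. At pH 8, F1 and 9 interconvert through the enediol, so the mixture should drain into 10 (dynamic reductive kinetic resolution). This fallback sets out from 9 (with F1), replaces step 4 and comes back at 10.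

Step 4. Hydride may be delivered along the axial trajectory (3-epimer), or the lithium alkoxides of 9 may undergo retro-aldol opening or β-elimination before reduction. Fallback: reagent control under non-basic conditions replaces the basic, substrate-controlled hydride. Asymmetric transfer hydrogenation with RuCl(p-cymene)[(R,R)-TsDPEN] (or its enantiomer, whichever is matched with 9), HCO2H/Et3N 5:2, CH2Cl2, rt, is used. It sets out from 9 and comes back at 10; no new compound is made.

Step 2. Enolisation may go toward the methyl group, giving the regioisomeric 2,3-bis(silyloxy)prop-1-ene, which would enter the cycloaddition through C2.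

Further compounds
F1 | step 3 | benzyl (1R,3R,4R)-3-(tert-butoxy)-1,4-dihydroxy-5-oxocyclohexane-1-carboxylate | CC(C)(C)O[C@@H]1C[C@](O)(C(=O)OCc2ccccc2)CC(=O)[C@@H]1O
F0 | step 4 | none | none
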